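**Strategy.** The target is cut at the enone into 2,2-dimethylchroman-6-carbaldehyde and a resacetophenone-derived methyl ketone that carries the dihydrofuran (ring B). Ring B is not closed directly. Its O1–C2(H)–C(CH3)2–OH array has the ring oxygen and the tertiary hydroxyl on neighbouring carbons, so it is the transposed form of a 2,2-dimethylchroman-3-ol. A linear chromene is epoxidised enantioselectively and opened reductively to the (3S)-chromanol, whose triflate is then solvolysed. O1 shifts from C(CH3)2 to the carbinol carbon through an oxiranium ion, and water caps the tertiary carbon. One operation contracts pyran to dihydrofuran, inverts the carbinol centre to (R) and installs the tertiary alcohol.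

Key step: step 6

Remark: 2,2-dimethylchroman-6-carbaldehyde is taken as a catalogue building block. Chroman numbering (O1, C2, C3, C4, C4a, C5–C8, C8a) is used for the six-membered precursors and benzofuran numbering for the contracted products.

Step 1
Reactants: 1 2,4-dihydroxyacetophenone; 2 isoprene
Product: 3 1-(7-hydroxy-2,2-dimethylchroman-6-yl)ethanone
Conditions: Amberlyst 15, THF/heptane, 65 °C, slow addition of 2; chromatography
Reagents that add atoms: none
Why: Acid-catalysed Friedel–Crafts prenylation followed by Markovnikov hydroalkoxylation (one-pot chroman annulation), in which the dimethylallyl cation attacks C5 of 1 (para to the chelated 2-OH, ortho to the 4-OH, far less crowded than C3 between the two oxygens) and the free 4-OH then closes the linear chroman, the minor angular isomer being removed by chromatography.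

Step 2
Reactants: 3 1-(7-hydroxy-2,2-dimethylchroman-6-yl)ethanone
Product: 4 1-(7-hydroxy-2,2-dimethyl-2H-chromen-6-yl)ethanone
Conditions: DDQ, 1,4-dioxane, reflux
Reagents that add atoms: none
Why: DDQ dehydrogenation, in which hydride abstraction from benzylic C4 is assisted by O1 (ortho to C4a) and the 7-OH (para to C4a) and loss of a C3 proton gives the conjugated 2H-chromene.

Step 3
Reactants: 4 1-(7-hydroxy-2,2-dimethyl-2H-chromen-6-yl)ethanone
Product: 5 6-acetyl-2,2-dimethyl-2H-chromen-7-yl acetate
Conditions: Ac2O, pyridine, DMAP (cat.), CH2Cl2, 0 °C to rt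
Reagents that add atoms: acetic anhydride, CC(=O)OC(C)=O
Why: DMAP-catalysed O-acylation overcomes the hydrogen bond of the chelated phenol, and the acetate shields the phenol from the oxidant and from Tf2O, tempers the donor power of ring A in step 6 and needs no separate removal step.

Step 4
Reactants: 5 6-acetyl-2,2-dimethyl-2H-chromen-7-yl acetate
Product: 6 (3S,4S)-6-acetyl-3,4-epoxy-2,2-dimethylchroman-7-yl acetate
Conditions: (S,S)-(salen)MnCl (cat.; salen = dianion of N,N'-bis(3,5-di-tert-butylsalicylidene)-1,2-cyclohexanediamine), mCPBA, NMO, CH2Cl2, −78 °C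
Reagents that add atoms: mCPBA, O=C(OO)c1cccc(Cl)c1
Why: Jacobsen–Katsuki epoxidation, for which 2,2-dimethyl-2H-chromenes with an acceptor at C6 are among the best substrates: the oxo-manganese species delivers oxygen to one face of the cis-alkene in a side-on approach, the (S,S)-ligand gives the (3S,4S)-epoxide as in the other members of this chromene class, and the cold anhydrous oxidant spares aryl acetate and ketone.

Step 5
Reactants: 6 (3S,4S)-6-acetyl-3,4-epoxy-2,2-dimethylchroman-7-yl acetate
Product: 7 (3S)-6-acetyl-3-hydroxy-2,2-dimethylchroman-7-yl acetate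
Conditions: H2 (1 atm), Pd/C, EtOAc, rt, stopped after one equivalent of H2
Reagents that add atoms: none
Why: Hydrogenolysis of a benzylic epoxide cleaves only the benzylic C4–O bond, so the C3–O bond and the (3S) configuration stay untouched, while aryl ketone and acetate should survive at one atmosphere.

Step 6
Reactants: 7 (3S)-6-acetyl-3-hydroxy-2,2-dimethylchroman-7-yl acetate
Product: 10 (2R)-5-acetyl-2-(2-hydroxypropan-2-yl)-2,3-dihydro-1-benzofuran-6-yl acetate, via secondary triflate 8 (not isolated), via bicyclic oxiranium ion 9 (not isolated)
Conditions: Tf2O, 2,6-di-tert-butyl-4-methylpyridine, CH2Cl2, −78 to −30 °C; then acetone/H2O (4:1), −30 °C to rt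
Reagents that add atoms: water, O; trifluoromethanesulfonic anhydride, O=S(=O)(OS(=O)(=O)C(F)(F)F)C(F)(F)F (its triflyl group stays only in 8 and 9)
Why: The alcohol is triflated chemoselectively (the phenol is masked as acetate), and in the half-chair that holds the C3–OTf bond pseudo-equatorial this bond lies antiperiplanar to C2–O1, so a lone pair of O1 displaces triflate from the rear while C2–O1 loosens toward a tertiary cation. This single O1–C3 bond formation closes the three-membered oxiranium ring in 3-exo-tet mode and at the same time the five-membered ring O1–C3–C4–C4a–C8a in 5-exo-tet mode, and water then opens the oxiranium ion at the tertiary carbon C2, which bears most of the positive charge, so that the old six-membered ring is cut. The closest known reaction type is the solvolytic ring contraction of tetrahydropyran-3-yl sulfonates by participation of the ring oxygen (pyranoside 2-triflates to 2,5-anhydro sugars, 3-halo- or 3-sulfonyloxy-2,2-dimethyltetrahydropyrans to 2-(2-hydroxypropan-2-yl)tetrahydrofurans), the reverse of the Zn(OAc)2-mediated expansion of tetrahydrofuran mesylates. The only stereocentre is controlled by the substrate: C3 undergoes one clean inversion without a free secondary cation, so (3S)-8 should give (2R)-10 with transfer of the enantiopurity set in step 4. The step needs migration of O1 in preference to the C2 methyl group and the C4 hydrogen, and capture by water in preference to proton loss; the tertiary-cation character at C2, the weakly donating 7-acetoxy group (para to C4a, it makes a C4 benzylic cation less attractive than a free phenol would), the hindered non-nucleophilic base and the large excess of water at low temperature are meant to secure this. Attack of water at C3 would only return 7 by double inversion.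

Step 7
Reactants: 10 (2R)-5-acetyl-2-(2-hydroxypropan-2-yl)-2,3-dihydro-1-benzofuran-6-yl acetate; 11 2,2-dimethylchroman-6-carbaldehyde
Product: 13 (E)-3-(2,2-dimethylchroman-6-yl)-1-[(2R)-6-hydroxy-2-(2-hydroxypropan-2-yl)-2,3-dihydro-1-benzofuran-5-yl]prop-2-en-1-one (target CNP0327385.2), via free phenol ketone 12 (not isolated)
Conditions: KOH (excess), EtOH/H2O, 0 °C to rt; then cold dilute HCl
Reagents that add atoms: none
Why: Claisen–Schmidt condensation, in which hydroxide first saponifies the aryl acetate, the methyl ketone enolate adds to the non-enolisable aldehyde and E1cB loss of water gives the thermodynamically favoured E-enone, while C2 of ring B bears no acidic hydrogen and is not touched.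

**Compound list**
1 | 2,4-dihydroxyacetophenone | CC(=O)c1ccc(O)cc1O | starting material
2 | isoprene | C=CC(C)=C | starting material
3 | 1-(7-hydroxy-2,2-dimethylchroman-6-yl)ethanone | CC(=O)c1cc2c(cc1O)OC(C)(C)CC2 | intermediate
4 | 1-(7-hydroxy-2,2-dimethyl-2H-chromen-6-yl)ethanone | CC(=O)c1cc2c(cc1O)OC(C)(C)C=C2 | intermediate
5 | 6-acetyl-2,2-dimethyl-2H-chromen-7-yl acetate | CC(=O)c1cc2c(cc1OC(C)=O)OC(C)(C)C=C2 | intermediate
6 | (3S,4S)-6-acetyl-3,4-epoxy-2,2-dimethylchroman-7-yl acetate | CC(=O)c1cc2c(cc1OC(C)=O)OC(C)(C)[C@H]3O[C@@H]23 | intermediate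
7 | (3S)-6-acetyl-3-hydroxy-2,2-dimethylchroman-7-yl acetate | CC(=O)c1cc2c(cc1OC(C)=O)OC(C)(C)[C@@H](O)C2 | intermediate
8 | (3S)-6-acetyl-2,2-dimethyl-3-(trifluoromethylsulfonyloxy)chroman-7-yl acetate | CC(=O)c1cc2c(cc1OC(C)=O)OC(C)(C)[C@@H](OS(=O)(=O)C(F)(F)F)C2 | intermediate
9 | bicyclic oxiranium triflate (O1 bonded to C8a, C2 and inverted C3) | CC(=O)c1cc2c(cc1OC(C)=O)[O+]3C(C)(C)[C@H]3C2.[O-]S(=O)(=O)C(F)(F)F | intermediate
10 | (2R)-5-acetyl-2-(2-hydroxypropan-2-yl)-2,3-dihydro-1-benzofuran-6-yl acetate | CC(=O)c1cc2c(cc1OC(C)=O)O[C@@H](C(C)(C)O)C2 | intermediate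
11 | 2,2-dimethylchroman-6-carbaldehyde | CC1(C)CCc2cc(C=O)ccc2O1 | starting material
12 | 1-[(2R)-6-hydroxy-2-(2-hydroxypropan-2-yl)-2,3-dihydro-1-benzofuran-5-yl]ethanone | CC(=O)c1cc2c(cc1O)O[C@@H](C(C)(C)O)C2 | intermediate
13 | (E)-3-(2,2-dimethylchroman-6-yl)-1-[(2R)-6-hydroxy-2-(2-hydroxypropan-2-yl)-2,3-dihydro-1-benzofuran-5-yl]prop-2-en-1-one | CC1(C)CCc2cc(/C=C/C(=O)c3cc4c(cc3O)O[C@@H](C(C)(C)O)C4)ccc2O1 | target

Total step count: 7. Longest linear sequence: 7 steps (1 to 13); 11 enters in the last step.

**Steps most likely to fail**

Step 6. Participation of O1 is weakened by conjugation with the para acetyl group. It may therefore be outrun by a hydride shift from C4 or by elimination. The cationic intermediate may also lose a proton instead of taking up water, or the tertiary alcohol may re-ionise in the acidic medium with re-expansion of the ring. The fallback sets out from 7 and comes back at 10, and it separates the skeletal change from the hydration. The triflate is generated as before, but in dry CH2Cl2 without any water. The oxiranium ion then ends by loss of a methyl proton to the hindered base and gives (2R)-5-acetyl-2-(prop-1-en-2-yl)-2,3-dihydro-1-benzofuran-6-yl acetate F1. A Mukaiyama hydration (Mn(dpm)3 cat., PhSiH3, O2, iPrOH, 0 °C, then P(OEt)3) adds water in the Markovnikov sense by hydrogen-atom transfer. This is a neutral radical path that cannot re-open the new ring, and it returns to 10.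

Step 1. Electrophilic attack may be poorly selective between C5 and C3, and double alkylation may occur. The fallback sets out from 1 and comes back at 4, bypassing steps 1 and 2, and it fixes the position with a halogen. Bromination (Br2, AcOH) goes to C5 and gives 1-(5-bromo-2,4-dihydroxyphenyl)ethanone F2. A Mizoroki–Heck coupling with 2-methylbut-3-en-2-ol (Pd(OAc)2, P(o-tol)3, Et3N, DMF, 100 °C) gives (E)-1-[2,4-dihydroxy-5-(3-hydroxy-3-methylbut-1-enyl)phenyl]ethanone F3. Acid-catalysed cyclodehydration through the allyl cation (PPTS, toluene, reflux) then closes the 2H-pyran ring to 4.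

Step 5. The aryl ketone may be reduced concurrently, or palladium may isomerise the epoxide by hydride shift, which would erase the C3 stereocentre. The fallback sets out from 6 and comes back at 7, and it replaces the metal surface by a halohydrin and radical sequence. LiBr/AcOH in THF opens the epoxide at benzylic C4 with inversion to the trans-bromohydrin (3R,4R)-6-acetyl-4-bromo-3-hydroxy-2,2-dimethylchroman-7-yl acetate F4. The C3–O bond is unchanged; the descriptor changes only because of the bromine. Radical debromination ((Me3Si)3SiH, AIBN, toluene, 80 °C) removes the C4 bromine, leaves ketone and acetate alone and gives 7.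

**Further compounds**
F1 | step 6 | (2R)-5-acetyl-2-(prop-1-en-2-yl)-2,3-dihydro-1-benzofuran-6-yl acetate | CC(=O)c1cc2c(cc1OC(C)=O)O[C@@H](C(C)=C)C2
F2 | step 1 | 1-(5-bromo-2,4-dihydroxyphenyl)ethanone | CC(=O)c1cc(Br)c(O)cc1O
F3 | step 1 | (E)-1-[2,4-dihydroxy-5-(3-hydroxy-3-methylbut-1-enyl)phenyl]ethanone | CC(=O)c1cc(/C=C/C(C)(C)O)c(O)cc1O
F4 | step 5 | (3R,4R)-6-acetyl-4-bromo-3-hydroxy-2,2-dimethylchroman-7-yl acetate | CC(=O)c1cc2c(cc1OC(C)=O)OC(C)(C)[C@@H](O)[C@@H]2Br
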